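**Retrosynthetic overview**

1. Target 20 ⇐ diol 16 + (S)-3-methylpentanoic acid 19 (acylation of O15); the axial C3 hydroxyl ⇐ 3-ketone 14 (bulky hydride).
2. Ring A ⇐ radical closure of the C3–C4 bond in isopropenyl aldehyde 12; 12 ⇐ keto-aldehyde 9 (twofold methylenation, then hydroformylation of the C10 vinyl group).
3. The plan rests on ring B (C5–C10): a cyclohexene with the C7=C8 olefin, the C8 methyl, the C9 side chain and the contiguous C9–C10–C5 stereotriad. This is the imprint of a 1-alkyl-2-methyl diene (C6=C7–C8=C9) on a trisubstituted dienophile (C5=C10), so 9 ⇐ 5 + 8 by a catalytic enantioselective Diels–Alder reaction forming C5–C6 and C9–C10.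
4. Diene 5 ⇐ geraniol (silylation, allylic oxidation, methylenation); dienophile 8 ⇐ methylglyoxal (Wittig); acid 19 ⇐ (S)-1-bromo-2-methylbutane.
5. Ring order: ring B first (step 6), ring A second (step 9).

Key step: step 6

Remark: labdane numbering is used (ring A = C1–C5, C10; ring B = C5–C10; chain C11–C16; C17 on C8; C18 and C19 on C4; C20 on C10). The target is the (3S,5S,9R,10S) isomer: a trans-decalin with the C9 chain cis to the C10 methyl and an axial C3 hydroxyl trans to it.

Assumption: the sense of induction in step 6 is taken from the formyl C–H···O binding model of the oxazaborolidinium class, which for the (5S,9R,10S) adduct calls for the catalyst derived from (R)-α,α-diphenylprolinol. Should the adduct prove antipodal, the (S)-prolinol catalyst would be used and nothing else would change.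

**Route**

Step 1
Reactants: 1 geraniol
Product: 2 geranyl tert-butyldimethylsilyl ether
Conditions: TBSCl, imidazole, CH2Cl2, 0 °C → rt
Reagents that add atoms: tert-butyldimethylsilyl chloride, CC(C)(C)[Si](C)(C)Cl
Why: O-silylation of the primary allylic alcohol (silyl ether formation); no stereocentre is formed and both olefin geometries are untouched.

Step 2
Reactants: 2 geranyl tert-butyldimethylsilyl ether
Product: 3 (2E,6E)-8-(tert-butyldimethylsilyloxy)-2,6-dimethylocta-2,6-dien-1-ol
Conditions: SeO2 (0.3 equiv), t-BuOOH (70% aq.), salicylic acid (cat.), CH2Cl2, rt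
Reagents that add atoms: tert-butyl hydroperoxide, CC(C)(C)OO; selenium dioxide (catalytic oxygen carrier), O=[Se]=O
Why: Riley allylic oxidation (ene reaction, then [2,3]-sigmatropic shift) should attack the more electron-rich terminal olefin at its (E)-methyl group and return the (E)-allylic alcohol, the 2,3-olefin being deactivated by its allylic oxygen.

Step 3
Reactants: 3 (2E,6E)-8-(tert-butyldimethylsilyloxy)-2,6-dimethylocta-2,6-dien-1-ol
Product: 4 (2E,6E)-8-(tert-butyldimethylsilyloxy)-2,6-dimethylocta-2,6-dienal
Conditions: MnO2 (activated, excess), CH2Cl2, rt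
Reagents that add atoms: none
Why: MnO2 oxidation of an allylic alcohol to the enal under neutral conditions, which keeps the (E)-geometry.

Step 4
Reactants: 4 (2E,6E)-8-(tert-butyldimethylsilyloxy)-2,6-dimethylocta-2,6-dienal
Product: 5 (2E,6E)-3,7-dimethylnona-2,6,8-trienyl tert-butyldimethylsilyl ether
Conditions: Ph3PCH3Br, KOt-Bu, THF, 0 °C
Reagents that add atoms: methyltriphenylphosphonium bromide, C[P+](c1ccccc1)(c1ccccc1)c1ccccc1.[Br-]
Why: Wittig methylenation of the enal gives the terminal diene without touching the trisubstituted (E)-olefin, so the chain stays trans to the new vinyl group (the outside position of the diene).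

Step 5
Reactants: 6 methylglyoxal; 7 2-(triphenylphosphoranylidene)propanal
Product: 8 (E)-2-methyl-4-oxopent-2-enal
Conditions: 6 (40% aq., 2 equiv), CH2Cl2, rt → 40 °C
Reagents that add atoms: none
Why: Wittig olefination with a stabilised ylide: only the highly electrophilic aldehyde carbon of methylglyoxal should react, and the stabilised ylide gives the (E)-olefin with formyl and acetyl trans.

Step 6
Reactants: 5 (2E,6E)-3,7-dimethylnona-2,6,8-trienyl tert-butyldimethylsilyl ether; 8 (E)-2-methyl-4-oxopent-2-enal
Product: 9 (1S,2R,6S)-6-acetyl-2-[(3E)-5-(tert-butyldimethylsilyloxy)-3-methylpent-3-en-1-yl]-1,3-dimethylcyclohex-3-ene-1-carbaldehyde (ring B; labdane C10 formyl, C5 acetyl; 5S,9R,10S)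
Conditions: (R)-3,3-diphenyl-1-(o-tolyl)tetrahydro-1H,3H-pyrrolo[1,2-c][1,3,2]oxazaborole (20 mol%) protonated with Tf2NH (18 mol%), 8 (1.5 equiv), CH2Cl2, −78 → −40 °C
Reagents that add atoms: none
Why: The protonated oxazaborolidine binds the formyl oxygen of 8 (formyl C–H···O contact to the ring oxygen, enal s-trans), and the diene adds in a concerted, asynchronous [4+2] cycloaddition in which the unsubstituted terminus C6 bonds to C5, the carbon β to the bound aldehyde, ahead of the C9–C10 bond. The closest known reaction type is the oxazaborolidinium-catalysed enantioselective Diels–Alder reaction of α-methyl α,β-enals with acyclic dienes. Ring B is closed by this intermolecular suprafacial cycloaddition, which makes both new ring bonds (C5–C6 and C9–C10) and leaves the C7=C8 olefin with its methyl group in place. C10 is set by the catalyst, whose carbinol phenyl group covers one face of the bound enal; C5 follows from the (E)-geometry of 8, which holds formyl and acetyl trans; C9 follows from the (E)-geometry of the C8=C9 diene bond and a transition state with formyl exo and the C10 methyl and acetyl groups endo, so that C11 ends cis to C20. The step needs ortho regiochemistry, formyl-exo diastereoselectivity and one enantioface: the 1-alkyl substituent of the diene together with formyl-selective activation (a ketone-bound complex would have to bond first at the fully substituted C10) should secure the first, the α-methyl group and the endo-seeking acetyl group the second, and the chiral boron centre the third.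

Step 7
Reactants: 9 keto-aldehyde (ring B adduct)
Product: 11 bis-olefin (ring B with C10 vinyl and C5 isopropenyl groups, configuration as in 9), via vinyl ketone 10 (not isolated)
Conditions: Ph3PCH3Br (4 equiv), KOt-Bu (3.8 equiv), THF, 0 → 40 °C
Reagents that add atoms: methyltriphenylphosphonium bromide, C[P+](c1ccccc1)(c1ccccc1)c1ccccc1.[Br-]
Why: Twofold Wittig methylenation, the formyl group reacting first (to 10) and the hindered methyl ketone on warming; a slight excess of the salt over KOt-Bu leaves no free alkoxide, which guards C5, the only enolisable stereocentre.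

Step 8
Reactants: 11 bis-olefin
Product: 12 3-(ring B-C10-yl)propanal (C1–C2–C3 chain ending in the C3 aldehyde; C5 isopropenyl)
Conditions: Rh(acac)(CO)2 (2 mol%), PPh3 (20 mol%), CO/H2 (1:1, 10 bar), toluene, 50 °C
Reagents that add atoms: carbon monoxide, [C-]#[O+]
Why: Rhodium-catalysed hydroformylation should take the monosubstituted vinyl group in preference to the 1,1-disubstituted and trisubstituted olefins and, since the vinyl group sits on the quaternary C10, give only the linear aldehyde.

Step 9
Reactants: 12 isopropenyl aldehyde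
Product: 13 (3RS,5S,9R,10S)-15-(tert-butyldimethylsilyloxy)labda-7,13E-dien-3-ol (mixture of C3 epimers)
Conditions: Fe(acac)3 (0.5 equiv), PhSiH3 (2.5 equiv), EtOH (degassed), 60 °C
Reagents that add atoms: none
Why: Hydrogen-atom transfer from the iron hydride to the isopropenyl group gives the tertiary C4 radical, which adds 6-exo to the formyl carbon before the alkoxy radical is reduced and protonated (MHAT reductive alkene–aldehyde radical cyclization); the trans ring fusion is fixed by C5 and C10, and C3 is left uncontrolled because step 10 erases it.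

Step 10
Reactants: 13 C3-epimeric alcohols
Product: 14 (5S,9R,10S)-15-(tert-butyldimethylsilyloxy)labda-7,13E-dien-3-one
Conditions: Dess–Martin periodinane, CH2Cl2, rt
Reagents that add atoms: none
Why: Dess–Martin oxidation converges both C3 epimers on one ketone without touching the olefins or the silyl ether.

Step 11
Reactants: 14 3-ketone
Product: 15 (3S,5S,9R,10S)-15-(tert-butyldimethylsilyloxy)labda-7,13E-dien-3-ol (axial hydroxyl)
Conditions: LiBH(s-Bu)3, THF, −78 °C; then H2O
Reagents that add atoms: none
Why: Ketone reduction by a bulky trialkylborohydride: hydride should approach C3 along the equatorial trajectory, away from the axial hydrogens at C1 and C5, and give the axial (3S) alcohol trans to the C10 methyl, as is usual for 4,4-dimethyl-3-oxo trans-decalins.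

Step 12
Reactants: 15 axial alcohol silyl ether
Product: 16 (3S,5S,9R,10S)-labda-7,13E-diene-3,15-diol
Conditions: Bu4NF, THF, 0 °C → rt
Reagents that add atoms: none
Why: Fluoride-mediated desilylation frees the primary allylic O15 hydroxyl; no stereocentre is involved.

Step 13
Reactants: 17 (S)-1-bromo-2-methylbutane
Product: 19 (S)-3-methylpentanoic acid, via (S)-2-methylbutylmagnesium bromide 18 (not isolated)
Conditions: Mg, THF, reflux; CO2 (solid), −78 °C → rt; aq. HCl
Reagents that add atoms: carbon dioxide, O=C=O
Why: Grignard formation and carboxylation lengthen the chain by one carbon; the stereocentre is β to magnesium and is not touched, so the (S)-configuration of 17 is carried into the acid.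

Step 14
Reactants: 16 diol; 19 (S)-3-methylpentanoic acid
Product: 20 (3S,5S,9R,10S)-3-hydroxylabda-7,13E-dien-15-yl (S)-3-methylpentanoate (target)
Conditions: 19 (1.05 equiv), N,N'-diisopropylcarbodiimide, DMAP (10 mol%), CH2Cl2, 0 °C
Reagents that add atoms: none
Why: Steglich esterification should acylate the unhindered primary allylic hydroxyl at O15 and leave the axial, neopentyl-type C3 hydroxyl next to the gem-dimethyl group; no stereocentre is affected.

**Compound list**

1 | geraniol | CC(C)=CCC/C(C)=C/CO | starting material
2 | geranyl tert-butyldimethylsilyl ether | CC(C)=CCC/C(C)=C/CO[Si](C)(C)C(C)(C)C | intermediate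
3 | (2E,6E)-8-(tert-butyldimethylsilyloxy)-2,6-dimethylocta-2,6-dien-1-ol | OC/C(C)=C/CC/C(C)=C/CO[Si](C)(C)C(C)(C)C | intermediate
4 | (2E,6E)-8-(tert-butyldimethylsilyloxy)-2,6-dimethylocta-2,6-dienal | O=C/C(C)=C/CC/C(C)=C/CO[Si](C)(C)C(C)(C)C | intermediate
5 | (2E,6E)-3,7-dimethylnona-2,6,8-trienyl tert-butyldimethylsilyl ether | C=C/C(C)=C/CC/C(C)=C/CO[Si](C)(C)C(C)(C)C | intermediate
6 | methylglyoxal | CC(=O)C=O | starting material
7 | 2-(triphenylphosphoranylidene)propanal | CC(C=O)=P(c1ccccc1)(c1ccccc1)c1ccccc1 | starting material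
8 | (E)-2-methyl-4-oxopent-2-enal | O=C/C(C)=C/C(C)=O | intermediate
9 | (1S,2R,6S)-6-acetyl-2-[(3E)-5-(tert-butyldimethylsilyloxy)-3-methylpent-3-en-1-yl]-1,3-dimethylcyclohex-3-ene-1-carbaldehyde | O=C[C@@]1(C)[C@H](CC/C(C)=C/CO[Si](C)(C)C(C)(C)C)C(C)=CC[C@@H]1C(C)=O | intermediate
10 | vinyl ketone (C10 vinyl, C5 acetyl; configuration as in 9) | C=C[C@@]1(C)[C@H](CC/C(C)=C/CO[Si](C)(C)C(C)(C)C)C(C)=CC[C@@H]1C(C)=O | intermediate (not isolated)
11 | bis-olefin (C10 vinyl, C5 isopropenyl; configuration as in 9) | C=C[C@@]1(C)[C@H](CC/C(C)=C/CO[Si](C)(C)C(C)(C)C)C(C)=CC[C@@H]1C(C)=C | intermediate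
12 | isopropenyl aldehyde (C10–CH2CH2CHO, C5 isopropenyl; configuration as in 9) | O=CCC[C@@]1(C)[C@H](CC/C(C)=C/CO[Si](C)(C)C(C)(C)C)C(C)=CC[C@@H]1C(C)=C | intermediate
13 | (3RS,5S,9R,10S)-15-(tert-butyldimethylsilyloxy)labda-7,13E-dien-3-ol, C3 epimers | CC(C)(C)[Si](C)(C)OC/C=C(\C)CC[C@@H]1C(C)=CC[C@@H]2C(C)(C)C(O)CC[C@@]12C | intermediate
14 | (5S,9R,10S)-15-(tert-butyldimethylsilyloxy)labda-7,13E-dien-3-one | CC(C)(C)[Si](C)(C)OC/C=C(\C)CC[C@@H]1C(C)=CC[C@@H]2C(C)(C)C(=O)CC[C@@]12C | intermediate
15 | (3S,5S,9R,10S)-15-(tert-butyldimethylsilyloxy)labda-7,13E-dien-3-ol | CC(C)(C)[Si](C)(C)OC/C=C(\C)CC[C@@H]1C(C)=CC[C@@H]2C(C)(C)[C@@H](O)CC[C@@]12C | intermediate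
16 | (3S,5S,9R,10S)-labda-7,13E-diene-3,15-diol | OC/C=C(\C)CC[C@@H]1C(C)=CC[C@@H]2C(C)(C)[C@@H](O)CC[C@@]12C | intermediate
17 | (S)-1-bromo-2-methylbutane | CC[C@H](C)CBr | starting material
18 | (S)-2-methylbutylmagnesium bromide | CC[C@H](C)C[Mg]Br | intermediate (not isolated)
19 | (S)-3-methylpentanoic acid | CC[C@H](C)CC(=O)O | intermediate
20 | (3S,5S,9R,10S)-3-hydroxylabda-7,13E-dien-15-yl (S)-3-methylpentanoate | CC[C@H](C)CC(=O)OC/C=C(\C)CC[C@@H]1C(C)=CC[C@@H]2C(C)(C)[C@@H](O)CC[C@@]12C | target

**Step count**

Total: 14 steps. Longest linear sequence: 12 steps (steps 1–4, 6–12, 14).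

**Steps most likely to fail**

1. Step 6 (key cycloaddition). What may go wrong: the ketone oxygen of 8 competes with the formyl group for the boron centre, and formyl-endo approach competes with formyl-exo approach, so that regio-, exo- and enantiofacial control are eroded. Fallback: the ketone is replaced by an ester, a much weaker donor toward boron. The fallback sets out from triene 5 and commercial ethyl (E)-3-methyl-4-oxobut-2-enoate (O=C/C(C)=C/C(=O)OCC), combined under the same catalyst to give the aldehyde ester F1. Wittig methylenation of the formyl group (Ph3PCH3Br, KOt-Bu, THF) would give the vinyl ester F2. MeLi with CeCl3 (THF, −78 → 0 °C) would convert the ester into the dimethylcarbinol F3. Dehydration with SOCl2 and pyridine (CH2Cl2, −20 °C) should take a methyl hydrogen in preference to the hindered ring hydrogen at C5, and the route is rejoined at bis-olefin 11. This fallback removes the competing ketone but does not by itself correct a formyl-endo preference.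

2. Step 9 (ring A closure). What may go wrong: addition of the tertiary C4 radical to the formyl group is reversible, so fragmentation of the alkoxy radical, silane reduction of the aldehyde and hydrogen-atom transfer to the two trisubstituted olefins may outrun productive reduction of the alkoxy radical. Fallback: the acceptor is changed to a nitrile, which the silane does not reduce and for which hydrogen-atom-transfer cyclization of alkenyl nitriles to cyclic ketones is known chemistry. It sets out from aldehyde 12. NH2OH·HCl and pyridine (EtOH) would give the oxime F4, and 1,1'-carbonyldiimidazole (CH2Cl2) would dehydrate it to the nitrile F5. Fe(acac)3 and PhSiH3 in EtOH at 60 °C would then close ring A to the ketimine F6, which buffered aqueous acetic acid hydrolyses on work-up. The route is rejoined at ketone 14, so the oxidation of step 10 is not needed.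

3. Step 8 (hydroformylation). What may go wrong: insufficient discrimination between the vinyl and isopropenyl groups, or slow reaction at the neopentyl-type vinyl group, leading to over-formylated or unreacted material. Fallback: the two carbons are added by olefination instead of carbonylation. It sets out from keto-aldehyde 9. A Horner–Wadsworth–Emmons reaction with triethyl phosphonoacetate (NaH, THF), selective for the aldehyde, would give the keto enoate F7. Wittig methylenation of the ketone (Ph3PCH3Br, KOt-Bu, THF) would give the isopropenyl enoate F8. Copper-hydride conjugate reduction (Cu(OAc)2, 1,2-bis(diphenylphosphino)benzene, (EtO)2MeSiH, t-BuOH, toluene) would give the saturated ester F9. i-Bu2AlH in CH2Cl2 at −78 °C should stop at the aldehyde, and the route is rejoined at 12.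

**Further compounds**

F1 | step 6 | aldehyde ester (C10 formyl, C5 ethoxycarbonyl; configuration as in 9) | O=C[C@@]1(C)[C@H](CC/C(C)=C/CO[Si](C)(C)C(C)(C)C)C(C)=CC[C@@H]1C(=O)OCC
F2 | step 6 | vinyl ester (C10 vinyl, C5 ethoxycarbonyl) | C=C[C@@]1(C)[C@H](CC/C(C)=C/CO[Si](C)(C)C(C)(C)C)C(C)=CC[C@@H]1C(=O)OCC
F3 | step 6 | dimethylcarbinol (C10 vinyl, C5 2-hydroxyprop-2-yl) | C=C[C@@]1(C)[C@H](CC/C(C)=C/CO[Si](C)(C)C(C)(C)C)C(C)=CC[C@@H]1C(C)(C)O
F4 | step 9 | oxime of aldehyde 12 (E isomer shown) | O/N=C/CC[C@@]1(C)[C@H](CC/C(C)=C/CO[Si](C)(C)C(C)(C)C)C(C)=CC[C@@H]1C(C)=C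
F5 | step 9 | nitrile (C10–CH2CH2CN, C5 isopropenyl) | N#CCC[C@@]1(C)[C@H](CC/C(C)=C/CO[Si](C)(C)C(C)(C)C)C(C)=CC[C@@H]1C(C)=C
F6 | step 9 | (5S,9R,10S)-15-(tert-butyldimethylsilyloxy)labda-7,13E-dien-3-imine | CC(C)(C)[Si](C)(C)OC/C=C(\C)CC[C@@H]1C(C)=CC[C@@H]2C(C)(C)C(=N)CC[C@@]12C
F7 | step 8 | keto enoate (C10 (E)-2-ethoxycarbonylvinyl, C5 acetyl) | CCOC(=O)/C=C/[C@@]1(C)[C@H](CC/C(C)=C/CO[Si](C)(C)C(C)(C)C)C(C)=CC[C@@H]1C(C)=O
F8 | step 8 | isopropenyl enoate (C10 (E)-2-ethoxycarbonylvinyl, C5 isopropenyl) | CCOC(=O)/C=C/[C@@]1(C)[C@H](CC/C(C)=C/CO[Si](C)(C)C(C)(C)C)C(C)=CC[C@@H]1C(C)=C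
F9 | step 8 | saturated ester (C10–CH2CH2CO2Et, C5 isopropenyl) | CCOC(=O)CC[C@@]1(C)[C@H](CC/C(C)=C/CO[Si](C)(C)C(C)(C)C)C(C)=CC[C@@H]1C(C)=C
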